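**Remark on the chemistry:** 27 is an enolised 1,3-diketone whose enol forms interconvert; the C4-enol/C2-keto form is used for all names and SMILES, and every bicyclic compound carries the locants C1–C9 fixed in the analysis (exo at C7 = on the face of ring B turned away from C2 and C4, endo = turned towards them).

## Analysis of the target

The target 27 is a bicyclo[3.3.1]nonane-2,4,9-trione, enolised and acylated at C3 by a 3,4-dihydroxybenzoyl group. Ring A is C1–C2–C3–C4–C5–C9 and ring B is C1–C8–C7–C6–C5–C9, with C1 the prenyl bridgehead, C5 the geranyl bridgehead, C6 a CH2, C7 the prenyl-bearing CH, C8 the CMe2 carbon and C9 the bridging ketone (prenyl = 3-methylbut-2-en-1-yl, geranyl = (2E)-3,7-dimethylocta-2,6-dien-1-yl). There are three stereocentres (1S,5S,7S as drawn). C1 and C5 are quaternary bridgeheads that can only be set as a pair, because ring A must span them cis. The C7 prenyl group is endo, on the face of ring B that carries C2 and C4 and trans to both bridgehead side chains, so ring B is expected to leave the chair. The sensitive groups are four trisubstituted olefins (no strong acid, electrophilic oxidant or hydrogenation), a catechol (oxidised under base and air) and an acyl trione (retro-Claisen cleavage, acid-induced addition of the enol oxygen to a prenyl group). The difficulty lies in the C9 ketone flanked by two quaternary carbons, one of which (C1) adjoins the quaternary C8, in the two different bridgehead chains, in the absolute configuration, and in the endo C7 substituent, which is the one that carbon–carbon bond formation on the open exo face does not give. The strategy rests on C5: it carries two carbon chains (geranyl and C6) and lies between C4 and C9, both oxygenated. C5 therefore corresponds to the sp3 carbon of a locally symmetric 6,6-disubstituted 1,5-dimethoxycyclohexa-1,4-diene in which C4 and C9 are the methoxy-bearing carbons, C3 and C1 the nucleophilic CH carbons and C2 the ring CH2; bonding C1 to C8 breaks the symmetry and closes ring B.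

## Retrosynthetic reasoning

**Unmasking.** The catechol O–Si bonds and the C4 O–CH3 bond of 27 are cut last, giving 26 and then 25. The free catechol and the free acyl trione are the most fragile parts of the molecule. The methyl group also keeps C4 distinct from C2 through the whole sequence.

**C3–aroyl bond.** Cutting the bond between C3 and the aroyl carbonyl leads to 21 and the acid chloride 24 (from 23, from 22). In 21, C3 is the only C–H on the skeleton that can be metalated, an sp2 carbon between the C2 carbonyl and the methoxy-bearing C4. The aryl ketone is introduced after all borane and bridgehead-anion chemistry, in which it would be a liability.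

**C7 side chain.** The prenyl group at C7 is cut between its CH2 and its olefinic CH, together with the C7–H bond, which leads to the 7-methylidene compound 18 and the vinyl bromide 19. The forward reaction adds hydrogen, not carbon, to C7 from the open exo face, so the carbon chain is pushed to the endo side; this is the only simple way to obtain the endo configuration. 18 comes from the ketone 17 and that from the alcohol 16.

**C1–prenyl bond.** Cutting C1–CH2 gives 15 back to 13 and prenyl bromide 14. C1 is the only bridgehead with a hydrogen and is flanked by the C2 and C9 carbonyls. For the carbanion to form there and nowhere else, C3 must carry a silyl block and the C7 oxygen a silyl ether, both installed in one operation on 12 and both removed in one operation from 15. The C7 ketone is made only afterwards, because it would enolise towards C6.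

**Oxidation level of ring A and the C7/C9 oxygens.** The C9 ketone and the C7 hydroxyl of 12 are the two halves of one ketal in 11. The C2 carbonyl of 11 comes from the allylic CH2 of the enol ether in 10. The oxidation is placed before the ketal cleavage: an enol ether would not survive Lewis-acid ketal opening, whereas the vinylogous ester does.

**Key disconnection.** In 10 the C1–C8 bond and the O–C9 bond are cut, which opens ring B and the oxygen bridge and returns the locally symmetric diene 9 with one epoxide stereocentre. C1–C8 is the hardest bond of the skeleton (bridgehead carbon to quaternary carbon) and is best made from a tertiary cation and an enol ether. The gain is two rings, one skeletal bond and three stereocentres from a single centre that asymmetric epoxidation supplies.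

**Assembly of the precursor.** 9 is cut at the bond between the ring carbon and the epoxide CH2 (to 4 and the bromide 8) and 4 at the bond to the geranyl CH2 (to 2 and 3). Both are alkylations of the same doubly allylic carbon, and 2 is the Birch product of 1. The bromide 8 comes from the sulfonate 7 and that from prenol 5 through the epoxy alcohol 6.

## Alternatives that were turned down

**Alternative 1:** Ring B is opened at C5–C6 (and, one step earlier, C1–C8 by a Claisen rearrangement), which leads to the achiral allylic carbonate A2, a 2,2-disubstituted cyclohexane-1,3-dione whose C1 already bears prenyl and the CMe2–C(=CH2)–CH2O unit. In the forward step a zerovalent palladium catalyst with a chiral P,N ligand ionises the carbonate, and the enolate of one of the two enantiotopic ketones closes ring B through C5 at the allyl terminus to give the dione A1.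
- For: the asymmetric induction is catalytic on an achiral substrate. A1 already contains quaternary C1 with its prenyl group, the C8 gem-dimethyl group and the 7-methylidene handle, so the C7 oxidation, the olefination and the bridgehead prenylation of the chosen route are not needed; on these points it is stronger. The C1/C8 pair is made by a sigmatropic shift, which is dependable.
- Against: the chiral π-allyl unit must distinguish two ketones from a distance while a bridged six-membered ring forms, with O-alkylation and diene formation as competitors, and there is no close model for this. More important for this target, A1 is at the wrong oxidation level: C4 is a methylene and C5 a bridgehead CH. C4 oxygenation next to a bridgehead and geranylation of C5 would follow, which costs more steps than were saved and uses the same bridgehead chemistry.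
- Comparison: the chosen strategy offers the complete 2,4,9-oxygen pattern and the quaternary C5 from the first intermediate, and a ring closure of a known type.

**Alternative 2:** Both rings are unravelled at acyl–carbon bonds (C5–C9 and C2–C3) to the acyclic compound A4, in which quaternary C1 carries prenyl, a methyl ester (C2) and a thioester (C9), and the chain ends in the C4/aroyl 1,3-diketone. In the forward step two equivalents of a lithium amide give the diketone dianion; its terminal carbon C5 acylates the thioester (ring B), then C3 acylates the ester (ring A), giving A3.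
- For: A3 is the bis-silyl ether of the 7-methylidene analogue of the target, so only the C7 side chain and desilylation remain. In steps after the key reaction this is clearly stronger than the chosen route, which needs eleven.
- Against: the difficulty is moved into A4, whose C1 is an acyclic quaternary stereocentre with two different acyl groups next to quaternary C8, with no simple enantioselective access. The first Claisen joins a hindered tertiary carbanion to a neopentyl thioester and gives a β-diketone with no acidic hydrogen between C4 and C9, so nothing opposes its reversal. Only the diastereomer with the C4 and C2 chains cis can go on to ring A.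
- Comparison: the chosen strategy offers an irreversible ring closure and a stereochemical origin in one catalytic epoxidation, at the price of a longer end game.

**Alternative 3:** Ring A is cut at C2–C3 and C4–C5, leading to the achiral bridged cyclobutane-1,3-dione A6 and a two-carbon ynolate. In the forward step a chirally ligated lithium silylynolate adds to one of the two enantiotopic carbonyls, the four-membered ring fragments to a cyclohexanone enolate and an acylketene, and the enolate closes ring A on the ketene to give, after loss of silicon, the trione A5.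
- For: ring A with all three carbonyls arises in one operation on a ring B that already has every substituent and the methylidene handle, and C3 is left free; in step count it would be the shortest of all.
- Against: A6 is a strained dione with adjacent quaternary carbons for which no secure preparation exists. The step also needs a chiral ligand on a lithium ynolate to tell apart two carbonyls related by a mirror plane, followed by a fragmentation and recapture cascade, so several unprecedented events are stacked in one flask.
- Comparison: the chosen strategy uses only reactions with clear models for each bond and lets a single epoxide centre, not a new ligand effect, decide the absolute configuration.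

Key step: step 6

## Route

**Step 1**
Reactants: 1 1,3-dimethoxybenzene
Product: 2 1,5-dimethoxycyclohexa-1,4-diene
Conditions: Li, NH3 (l), t-BuOH, THF, −78 to −33 °C
Reagents that add atoms: none
Why: Birch reduction; the methoxy groups stay on the remaining double bonds, which gives the unconjugated diene with one CH2 (C6) flanked by both enol ethers.

**Step 2**
Reactants: 2 1,5-dimethoxycyclohexa-1,4-diene; 3 geranyl bromide
Product: 4 6-geranyl-1,5-dimethoxycyclohexa-1,4-diene
Conditions: t-BuLi, THF, −78 °C; then 3, −78 °C to rt
Reagents that add atoms: none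
Why: Deprotonation at C6 gives a cyclohexadienyl anion with its charge at C2, C4 and C6 and the oxygens on the nodal carbons; SN2 alkylation by the allylic bromide occurs at the central carbon and keeps the two enol ethers unconjugated.

**Step 3**
Reactants: 5 3-methylbut-2-en-1-ol
Product: 7 [(2R)-3,3-dimethyloxiran-2-yl]methyl 4-methylbenzenesulfonate, via [(2R)-3,3-dimethyloxiran-2-yl]methanol 6 (not isolated)
Conditions: Ti(OiPr)4 (cat.), D-(−)-diisopropyl tartrate (cat.), t-BuOOH, 4 Å MS, CH2Cl2, −20 °C; P(OMe)3; then TsCl, Et3N, DMAP (cat.), −10 °C
Reagents that add atoms: tert-butyl hydroperoxide CC(C)(C)OO; 4-methylbenzenesulfonyl chloride Cc1ccc(cc1)S(Cl)(=O)=O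
Why: Sharpless asymmetric epoxidation; the D-(−)-tartrate ligand delivers oxygen to the face that gives the (R)-epoxy alcohol (the L-(+)-ester gives the 2S series), and sulfonylation in the same flask avoids isolating the small water-soluble epoxy alcohol and gives a derivative on which the enantiomeric purity can be checked and raised if needed.

**Step 4**
Reactants: 7 [(2R)-3,3-dimethyloxiran-2-yl]methyl 4-methylbenzenesulfonate
Product: 8 (2S)-2-(bromomethyl)-3,3-dimethyloxirane
Conditions: LiBr, acetone, rt
Reagents that add atoms: lithium bromide [Li+].[Br-]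
Why: Finkelstein-type SN2 displacement at the primary carbon; the stereocentre is not touched, and the descriptor changes from R to S only because CH2Br outranks the ring carbon.

**Step 5**
Reactants: 4 6-geranyl-1,5-dimethoxycyclohexa-1,4-diene; 8 (2S)-2-(bromomethyl)-3,3-dimethyloxirane
Product: 9 6-{[(2R)-3,3-dimethyloxiran-2-yl]methyl}-6-geranyl-1,5-dimethoxycyclohexa-1,4-diene
Conditions: t-BuLi, THF, −78 to −40 °C; then 8, −78 °C to rt
Reagents that add atoms: none
Why: The tertiary C6–H is still the most acidic site (the other doubly allylic CH2 would put charge on the methoxy-bearing carbons); the anion displaces the primary bromide (SN2), the hindered secondary and tertiary oxirane carbons are not attacked, and C6 becomes quaternary but stays non-stereogenic because its two ring arms are identical.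

**Step 6**
Reactants: 9 6-{[(2R)-3,3-dimethyloxiran-2-yl]methyl}-6-geranyl-1,5-dimethoxycyclohexa-1,4-diene
Product: 10 5-geranyl-4,9-dimethoxy-8,8-dimethyl-7,9-epoxybicyclo[3.3.1]non-3-ene (C9 methyl ketal bridged by oxygen to the exo position of C7; C1 and C5 as in 27)
Conditions: TMSOTf (substoichiometric), 2,6-lutidine, CH2Cl2, −78 °C
Reagents that add atoms: none
Why: Silylation of the oxirane oxygen weakens its bond to the tertiary carbon C8, and the CH carbon of one methyl enol ether (C1) attacks C8 from the rear, the closest known reaction type being the Lewis-acid epoxide-initiated cation–olefin cyclisation with an enol ether as terminator, which is documented for 6,6-disubstituted 1,5-dimethoxycyclohexa-1,4-dienes with a 2,3-epoxyalkyl chain. Ring B closes in a 6-endo mode with respect to both the epoxide (opening at the tertiary end, not 5-exo attack at C7) and the enol ether. The C9 methoxy-oxocarbenium ion is then captured by the C7 silyloxy oxygen in a 5-exo closure that forms the 7-oxabicyclo[2.2.1]heptane ketal and releases the silyl group, so the silyl triflate turns over. The C7 centre controls the outcome: in the chair-like transition state the breaking C8–O bond must lie anti to the incoming C1, which places the C7–O bond equatorial (exo); with the R centre only one of the two diastereotopic enol ethers can do this, the other needing a boat. This fixes C5 and, because the bridge can only be cis, C1 in the sense of 27; C9 follows from the geometry of the oxygen bridge. Only the diastereomer with the exo oxygen can form the ketal, so isolating 10 also secures the bridgehead configuration. Chemoselectivity over the geranyl olefins follows from the much higher nucleophilicity of enol ethers, and 2,6-lutidine at −78 °C protects the second enol ether from triflic acid.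

**Step 7**
Reactants: 10 bridged methyl ketal
Product: 11 5-geranyl-4,9-dimethoxy-8,8-dimethyl-7,9-epoxybicyclo[3.3.1]non-3-en-2-one
Conditions: t-BuOOH, PhI(OAc)2, Cs2CO3, EtOAc, −20 °C
Reagents that add atoms: tert-butyl hydroperoxide CC(C)(C)OO
Why: Radical allylic C–H oxidation by tert-butylperoxy radicals; hydrogen abstraction is fastest at C2, whose allyl radical is stabilised by the methoxy group, and the allylic peroxide collapses under base to the C2 ketone (vinylogous ester), while the basic medium spares the ketal.

**Step 8**
Reactants: 11 vinylogous ester ketal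
Product: 12 5-geranyl-7-exo-hydroxy-4-methoxy-8,8-dimethylbicyclo[3.3.1]non-3-ene-2,9-dione
Conditions: Me2BBr, CH2Cl2, −78 °C; then aq. NaHCO3
Reagents that add atoms: water O
Why: Acetal cleavage with bromodimethylborane; the strained ketal collapses to a C9 bromo ether and a C7 borinate, both hydrolysed on work-up to the C9 ketone and the C7 alcohol with C7 unchanged (its C–O bond is not broken), and the vinylogous ester and olefins are inert at −78 °C.

**Step 9**
Reactants: 12 hydroxy dione
Product: 13 5-geranyl-4-methoxy-8,8-dimethyl-3-(trimethylsilyl)-7-exo-(trimethylsilyloxy)bicyclo[3.3.1]non-3-ene-2,9-dione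
Conditions: Me3SiCl, lithium 2,2,6,6-tetramethylpiperidide, THF, −78 °C
Reagents that add atoms: chlorotrimethylsilane C[Si](C)(C)Cl
Why: In situ trapping; the alkoxide is O-silylated and the kinetically favoured vinylic C3–H between the carbonyl and the methoxy-bearing carbon is lithiated and C-silylated (directed lithiation), which blocks C3 and masks the hydroxyl before the bridgehead is addressed.

**Step 10**
Reactants: 13 bis-silyl compound; 14 prenyl bromide
Product: 15 5-geranyl-4-methoxy-8,8-dimethyl-1-prenyl-3-(trimethylsilyl)-7-exo-(trimethylsilyloxy)bicyclo[3.3.1]non-3-ene-2,9-dione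
Conditions: LiN(i-Pr)2, THF, −78 to −40 °C; then 14
Reagents that add atoms: none
Why: Bridgehead lithiation–alkylation; with C3 blocked, C1–H between the C2 and C9 carbonyls is the only acidic hydrogen, and the pyramidal carbanion is alkylated by the allylic bromide with retention, which the bridgehead enforces.

**Step 11**
Reactants: 15 C1-prenylated bis-silyl compound
Product: 16 5-geranyl-7-exo-hydroxy-4-methoxy-8,8-dimethyl-1-prenylbicyclo[3.3.1]non-3-ene-2,9-dione
Conditions: Bu4NF, THF, 0 °C to rt
Reagents that add atoms: none
Why: Fluoride cleaves the silyl ether and protodesilylates the vinylsilane (the C3 carbanion is stabilised by the adjacent carbonyl), which restores C7–OH and C3–H in one operation.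

**Step 12**
Reactants: 16 hydroxy dione
Product: 17 5-geranyl-4-methoxy-8,8-dimethyl-1-prenylbicyclo[3.3.1]non-3-ene-2,7,9-trione
Conditions: Dess–Martin periodinane, NaHCO3, CH2Cl2, rt
Reagents that add atoms: none
Why: Dess–Martin oxidation of the secondary alcohol under buffered, non-acidic conditions that leave the vinylogous ester and the olefins untouched; the C7 centre, whose task ended in step 6, is removed.

**Step 13**
Reactants: 17 trione
Product: 18 5-geranyl-4-methoxy-8,8-dimethyl-7-methylidene-1-prenylbicyclo[3.3.1]non-3-ene-2,9-dione
Conditions: Zn, CH2Br2, TiCl4, THF/CH2Cl2, 0 °C to rt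
Reagents that add atoms: dibromomethane BrCBr
Why: Lombardo–Takai methylenation, a non-basic titanium–zinc methylene reagent suited to hindered enolisable ketones; C9 is shielded by two quaternary neighbours and C2 is a deactivated vinylogous ester carbonyl, so only C7 should react.

**Step 14**
Reactants: 18 7-methylidene compound; 19 1-bromo-2-methylprop-1-ene
Product: 21 5-geranyl-4-methoxy-8,8-dimethyl-1,7-endo-diprenylbicyclo[3.3.1]non-3-ene-2,9-dione, via 7-endo-[(9-borabicyclo[3.3.1]nonan-9-yl)methyl] alkylborane 20 (not isolated)
Conditions: 9-BBN, THF, 0 °C to rt; then 19, Pd(dppf)Cl2 (cat.), K3PO4 (aq.), DMF, 50 °C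
Reagents that add atoms: none
Why: Hydroboration followed by B-alkyl Suzuki–Miyaura coupling; 9-BBN adds only to the 1,1-disubstituted alkene (the trisubstituted olefins and the hindered or vinylogous carbonyls react far more slowly), boron goes to the terminal carbon and hydrogen to C7 from the exo face, because the endo face is blocked by C2 and C4, so the CH2B group is endo; coupling with 19 turns it into CH2–CH=CMe2 without touching C7.

**Step 15**
Reactants: 22 3,4-dihydroxybenzoic acid
Product: 23 triisopropylsilyl 3,4-bis(triisopropylsilyloxy)benzoate
Conditions: i-Pr3SiCl, imidazole, DMF, rt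
Reagents that add atoms: chlorotriisopropylsilane CC(C)[Si](Cl)(C(C)C)C(C)C
Why: Imidazole-promoted silylation of both phenols and the carboxylic acid; the bulky silyl ethers later withstand the vinyllithium and the demethylation.

**Step 16**
Reactants: 23 tris-silyl compound
Product: 24 3,4-bis(triisopropylsilyloxy)benzoyl chloride
Conditions: (COCl)2, DMF (cat.), CH2Cl2, 0 °C to rt
Reagents that add atoms: oxalyl chloride ClC(=O)C(Cl)=O
Why: Conversion of a silyl ester into the acid chloride by the Vilsmeier-type chloroiminium reagent under neutral conditions, which leaves the aryl silyl ethers intact.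

**Step 17**
Reactants: 21 diprenyl vinylogous ester; 24 3,4-bis(triisopropylsilyloxy)benzoyl chloride
Product: 25 3-[3,4-bis(triisopropylsilyloxy)benzoyl]-5-geranyl-4-methoxy-8,8-dimethyl-1,7-endo-diprenylbicyclo[3.3.1]non-3-ene-2,9-dione
Conditions: lithium 2,2,6,6-tetramethylpiperidide, THF, −78 °C; then 24, −78 to −40 °C
Reagents that add atoms: none
Why: Directed lithiation at C3, now the only acidic C–H (C1 and C5 are quaternary), followed by C-acylation of the vinyllithium with the aroyl chloride.

**Step 18**
Reactants: 25 aroylated methyl ether
Product: 26 3-[3,4-bis(triisopropylsilyloxy)benzoyl]-5-geranyl-4-hydroxy-8,8-dimethyl-1,7-endo-diprenylbicyclo[3.3.1]non-3-ene-2,9-dione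
Conditions: LiCl, DMSO, 120 °C, Ar
Reagents that add atoms: none
Why: Krapcho-type SN2 demethylation by chloride at the methyl of the vinylogous ester, whose 2-acyl-1,3-dione enolate is an excellent leaving group; the neutral medium spares the olefins, and any aryl silyl ether lost here converges in step 19.

**Step 19**
Reactants: 26 bis-silyl ether of the target
Product: 27 (1S,5S,7S)-3-(3,4-dihydroxybenzoyl)-5-geranyl-4-hydroxy-8,8-dimethyl-1,7-diprenylbicyclo[3.3.1]non-3-ene-2,9-dione
Conditions: Et3N·3HF, THF, 0 °C to rt
Reagents that add atoms: none
Why: Fluoride cleavage of the aryl silyl ethers in a weakly acidic buffer, which avoids both catecholate oxidation and acid-catalysed addition of the enol to a prenyl group.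

## Compound list

1 | 1,3-dimethoxybenzene | COc1cccc(OC)c1 | starting material
2 | 1,5-dimethoxycyclohexa-1,4-diene | COC1=CCC=C(OC)C1 | intermediate
3 | geranyl bromide, (2E)-1-bromo-3,7-dimethylocta-2,6-diene | CC(C)=CCC/C(C)=C/CBr | starting material
4 | 6-geranyl-1,5-dimethoxycyclohexa-1,4-diene | CC(C)=CCC/C(C)=C/CC1C(OC)=CCC=C1OC | intermediate
5 | 3-methylbut-2-en-1-ol | CC(C)=CCO | starting material
6 | [(2R)-3,3-dimethyloxiran-2-yl]methanol | OC[C@H]1OC1(C)C | intermediate
7 | [(2R)-3,3-dimethyloxiran-2-yl]methyl 4-methylbenzenesulfonate | Cc1ccc(cc1)S(=O)(=O)OC[C@H]1OC1(C)C | intermediate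
8 | (2S)-2-(bromomethyl)-3,3-dimethyloxirane | BrC[C@H]1OC1(C)C | intermediate
9 | 6-{[(2R)-3,3-dimethyloxiran-2-yl]methyl}-6-geranyl-1,5-dimethoxycyclohexa-1,4-diene | CC(C)=CCC/C(C)=C/CC1(C[C@H]2OC2(C)C)C(OC)=CCC=C1OC | intermediate
10 | 5-geranyl-4,9-dimethoxy-8,8-dimethyl-7,9-epoxybicyclo[3.3.1]non-3-ene (oxygen-bridged C9 methyl ketal, C7–O exo) | CC(C)=CCC/C(C)=C/C[C@]12C[C@@H](O3)C(C)(C)[C@H](CC=C1OC)[C@]23OC | intermediate
11 | 5-geranyl-4,9-dimethoxy-8,8-dimethyl-7,9-epoxybicyclo[3.3.1]non-3-en-2-one | CC(C)=CCC/C(C)=C/C[C@]12C[C@@H](O3)C(C)(C)[C@H](C(=O)C=C1OC)[C@]23OC | intermediate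
12 | 5-geranyl-7-exo-hydroxy-4-methoxy-8,8-dimethylbicyclo[3.3.1]non-3-ene-2,9-dione | CC(C)=CCC/C(C)=C/C[C@]12C[C@@H](O)C(C)(C)[C@H](C(=O)C=C1OC)C2=O | intermediate
13 | 5-geranyl-4-methoxy-8,8-dimethyl-3-(trimethylsilyl)-7-exo-(trimethylsilyloxy)bicyclo[3.3.1]non-3-ene-2,9-dione | CC(C)=CCC/C(C)=C/C[C@]12C[C@@H](O[Si](C)(C)C)C(C)(C)[C@H](C(=O)C([Si](C)(C)C)=C1OC)C2=O | intermediate
14 | prenyl bromide, 1-bromo-3-methylbut-2-ene | CC(C)=CCBr | starting material
15 | 5-geranyl-4-methoxy-8,8-dimethyl-1-prenyl-3-(trimethylsilyl)-7-exo-(trimethylsilyloxy)bicyclo[3.3.1]non-3-ene-2,9-dione | CC(C)=CCC/C(C)=C/C[C@]12C[C@@H](O[Si](C)(C)C)C(C)(C)[C@](CC=C(C)C)(C(=O)C([Si](C)(C)C)=C1OC)C2=O | intermediate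
16 | 5-geranyl-7-exo-hydroxy-4-methoxy-8,8-dimethyl-1-prenylbicyclo[3.3.1]non-3-ene-2,9-dione | CC(C)=CCC/C(C)=C/C[C@]12C[C@@H](O)C(C)(C)[C@](CC=C(C)C)(C(=O)C=C1OC)C2=O | intermediate
17 | 5-geranyl-4-methoxy-8,8-dimethyl-1-prenylbicyclo[3.3.1]non-3-ene-2,7,9-trione | CC(C)=CCC/C(C)=C/C[C@]12CC(=O)C(C)(C)[C@](CC=C(C)C)(C(=O)C=C1OC)C2=O | intermediate
18 | 5-geranyl-4-methoxy-8,8-dimethyl-7-methylidene-1-prenylbicyclo[3.3.1]non-3-ene-2,9-dione | CC(C)=CCC/C(C)=C/C[C@]12CC(=C)C(C)(C)[C@](CC=C(C)C)(C(=O)C=C1OC)C2=O | intermediate
19 | 1-bromo-2-methylprop-1-ene | CC(C)=CBr | starting material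
20 | 7-endo-[(9-borabicyclo[3.3.1]nonan-9-yl)methyl]-5-geranyl-4-methoxy-8,8-dimethyl-1-prenylbicyclo[3.3.1]non-3-ene-2,9-dione | CC(C)=CCC/C(C)=C/C[C@]12C[C@H](CB3C4CCCC3CCC4)C(C)(C)[C@](CC=C(C)C)(C(=O)C=C1OC)C2=O | intermediate
21 | 5-geranyl-4-methoxy-8,8-dimethyl-1,7-endo-diprenylbicyclo[3.3.1]non-3-ene-2,9-dione | CC(C)=CCC/C(C)=C/C[C@]12C[C@H](CC=C(C)C)C(C)(C)[C@](CC=C(C)C)(C(=O)C=C1OC)C2=O | intermediate
22 | 3,4-dihydroxybenzoic acid | OC(=O)c1ccc(O)c(O)c1 | starting material
23 | triisopropylsilyl 3,4-bis(triisopropylsilyloxy)benzoate | CC(C)[Si](OC(=O)c1ccc(O[Si](C(C)C)(C(C)C)C(C)C)c(O[Si](C(C)C)(C(C)C)C(C)C)c1)(C(C)C)C(C)C | intermediate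
24 | 3,4-bis(triisopropylsilyloxy)benzoyl chloride | ClC(=O)c1ccc(O[Si](C(C)C)(C(C)C)C(C)C)c(O[Si](C(C)C)(C(C)C)C(C)C)c1 | intermediate
25 | 3-[3,4-bis(triisopropylsilyloxy)benzoyl]-5-geranyl-4-methoxy-8,8-dimethyl-1,7-endo-diprenylbicyclo[3.3.1]non-3-ene-2,9-dione | CC(C)=CCC/C(C)=C/C[C@]12C[C@H](CC=C(C)C)C(C)(C)[C@](CC=C(C)C)(C(=O)C(C(=O)c3ccc(O[Si](C(C)C)(C(C)C)C(C)C)c(O[Si](C(C)C)(C(C)C)C(C)C)c3)=C1OC)C2=O | intermediate
26 | 3-[3,4-bis(triisopropylsilyloxy)benzoyl]-5-geranyl-4-hydroxy-8,8-dimethyl-1,7-endo-diprenylbicyclo[3.3.1]non-3-ene-2,9-dione | CC(C)=CCC/C(C)=C/C[C@]12C[C@H](CC=C(C)C)C(C)(C)[C@](CC=C(C)C)(C(=O)C(C(=O)c3ccc(O[Si](C(C)C)(C(C)C)C(C)C)c(O[Si](C(C)C)(C(C)C)C(C)C)c3)=C1O)C2=O | intermediate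
27 | (1S,5S,7S)-3-(3,4-dihydroxybenzoyl)-5-geranyl-4-hydroxy-8,8-dimethyl-1,7-diprenylbicyclo[3.3.1]non-3-ene-2,9-dione | CC(C)=CCC/C(C)=C/C[C@]12C[C@H](CC=C(C)C)C(C)(C)[C@](CC=C(C)C)(C(=O)C(C(=O)c3ccc(O)c(O)c3)=C1O)C2=O | target

## Step count and risk

Total step count: 19. Longest linear sequence: 15 steps (steps 1, 2, 5–14, 17–19; the branch from 5 through steps 3 and 4 is equally long).

Least certain steps:

**Step 6 (key step).** The most likely failure is incomplete capture of the C9 oxocarbenium ion by the hindered silyloxy oxygen, or acid-induced loss of the strained ketal and of the second enol ether during the reaction and work-up. This would lower the yield and remove the ketal as the built-in check on which enol ether reacted; a 1,2-hydride shift of the activated epoxide to a ketone is a further drain. The fallback stops the cascade after the C–C bond is formed and does not rely on the ketal. It sets out from 9, which is cyclised with a stoichiometric amount of Et3SiOTf and 2,6-di-tert-butyl-4-methylpyridine in CH2Cl2 at −78 °C and quenched with aqueous NaHCO3, so that the oxygen stays silylated and the oxocarbenium ion is hydrolysed to the ketone. This gives 5-geranyl-4-methoxy-8,8-dimethyl-7-exo-(triethylsilyloxy)bicyclo[3.3.1]non-3-en-9-one F1, from which a minor 7-endo diastereomer can be separated. The allylic oxidation of step 7 converts it into 5-geranyl-4-methoxy-8,8-dimethyl-7-exo-(triethylsilyloxy)bicyclo[3.3.1]non-3-ene-2,9-dione F2, and HF·pyridine in THF removes the silyl group, which returns to the route at 12.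

**Step 5.** The hindered tertiary anion may react slowly with the branched bromide, so that alkylation through a terminal carbon of the dienyl anion or base-induced destruction of the epoxy bromide competes. The fallback reverses the order of the two alkylations, so that the quaternary carbon is made with the more reactive allylic electrophile. It sets out from 2, which is lithiated with t-BuLi and alkylated with 8 to give 6-{[(2R)-3,3-dimethyloxiran-2-yl]methyl}-1,5-dimethoxycyclohexa-1,4-diene F3. A second lithiation at −78 °C followed at once by geranyl bromide 3, so that the anion is trapped before it can open the oxirane, returns to the route at 9.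

**Step 10.** C-alkylation of the bridgehead carbanion next to the quaternary C8 may be sluggish, with proton return on work-up. The fallback forms the C1–C bond by a radical, which is far less sensitive to crowding. It sets out from 13, which is lithiated with lithium 2,2,6,6-tetramethylpiperidide and quenched with I2 to give the 1-iodo derivative of 13 F4. Keck allylation with Bu3SnCH2CH=CH2 and Et3B/air gives the 1-allyl derivative of 13 F5, and cross-metathesis with 2-methylbut-2-ene and the second-generation Grubbs catalyst at room temperature, where the trisubstituted olefins are slow to react, returns to the route at 15.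

**Step 13.** The neopentyl C7 ketone may react slowly, so that enolisation or attack of the reagent on another carbonyl competes. The fallback replaces the titanium methylidene by a two-step Peterson olefination with a strongly nucleophilic, weakly basic organocerium reagent. It sets out from 17; Me3SiCH2Li/CeCl3 in THF at −78 °C adds to the most accessible ketone from the exo face to give the 7-endo-hydroxy-7-exo-(trimethylsilylmethyl) adduct of 17 F6, and KH in THF eliminates the silanolate and returns to the route at 18.

**Step 14.** Transmetalation of the branched, hindered alkylborane may be slow and lead to protodeboronation, and the borane may reduce a carbonyl; poor facial selectivity in the hydroboration is the less likely problem. The fallback keeps the hydroboration and replaces the boron coupling by a zinc coupling, which tolerates ketones. It sets out from 20, which is oxidised with NaBO3 to the 7-endo-hydroxymethyl compound F7. I2, PPh3 and imidazole give the 7-endo-iodomethyl compound F8, zinc insertion (Zn, LiCl, THF) gives the 7-endo-(iodozinciomethyl) compound F9, and Negishi coupling with 19 and Pd(PPh3)4 returns to the route at 21.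

## Further compounds

F1 | step 6 | 5-geranyl-4-methoxy-8,8-dimethyl-7-exo-(triethylsilyloxy)bicyclo[3.3.1]non-3-en-9-one | CC(C)=CCC/C(C)=C/C[C@]12C[C@@H](O[Si](CC)(CC)CC)C(C)(C)[C@H](CC=C1OC)C2=O
F2 | step 6 | 5-geranyl-4-methoxy-8,8-dimethyl-7-exo-(triethylsilyloxy)bicyclo[3.3.1]non-3-ene-2,9-dione | CC(C)=CCC/C(C)=C/C[C@]12C[C@@H](O[Si](CC)(CC)CC)C(C)(C)[C@H](C(=O)C=C1OC)C2=O
F3 | step 5 | 6-{[(2R)-3,3-dimethyloxiran-2-yl]methyl}-1,5-dimethoxycyclohexa-1,4-diene | COC1=CCC=C(OC)C1C[C@H]1OC1(C)C
F4 | step 10 | 5-geranyl-1-iodo-4-methoxy-8,8-dimethyl-3-(trimethylsilyl)-7-exo-(trimethylsilyloxy)bicyclo[3.3.1]non-3-ene-2,9-dione | CC(C)=CCC/C(C)=C/C[C@]12C[C@@H](O[Si](C)(C)C)C(C)(C)[C@](I)(C(=O)C([Si](C)(C)C)=C1OC)C2=O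
F5 | step 10 | 1-allyl-5-geranyl-4-methoxy-8,8-dimethyl-3-(trimethylsilyl)-7-exo-(trimethylsilyloxy)bicyclo[3.3.1]non-3-ene-2,9-dione | CC(C)=CCC/C(C)=C/C[C@]12C[C@@H](O[Si](C)(C)C)C(C)(C)[C@](CC=C)(C(=O)C([Si](C)(C)C)=C1OC)C2=O
F6 | step 13 | 5-geranyl-7-endo-hydroxy-4-methoxy-8,8-dimethyl-1-prenyl-7-exo-(trimethylsilylmethyl)bicyclo[3.3.1]non-3-ene-2,9-dione | CC(C)=CCC/C(C)=C/C[C@]12C[C@@](O)(C[Si](C)(C)C)C(C)(C)[C@](CC=C(C)C)(C(=O)C=C1OC)C2=O
F7 | step 14 | 5-geranyl-7-endo-(hydroxymethyl)-4-methoxy-8,8-dimethyl-1-prenylbicyclo[3.3.1]non-3-ene-2,9-dione | CC(C)=CCC/C(C)=C/C[C@]12C[C@H](CO)C(C)(C)[C@](CC=C(C)C)(C(=O)C=C1OC)C2=O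
F8 | step 14 | 5-geranyl-7-endo-(iodomethyl)-4-methoxy-8,8-dimethyl-1-prenylbicyclo[3.3.1]non-3-ene-2,9-dione | CC(C)=CCC/C(C)=C/C[C@]12C[C@H](CI)C(C)(C)[C@](CC=C(C)C)(C(=O)C=C1OC)C2=O
F9 | step 14 | 5-geranyl-7-endo-(iodozinciomethyl)-4-methoxy-8,8-dimethyl-1-prenylbicyclo[3.3.1]non-3-ene-2,9-dione | CC(C)=CCC/C(C)=C/C[C@]12C[C@H](C[Zn]I)C(C)(C)[C@](CC=C(C)C)(C(=O)C=C1OC)C2=O
A1 | alternative 1 | 8,8-dimethyl-7-methylidene-1-prenylbicyclo[3.3.1]nonane-2,9-dione | [C@H]12CC(=C)C(C)(C)[C@](CC=C(C)C)(C(=O)CC1)C2=O
A2 | alternative 1 | methyl 3-methyl-2-methylidene-3-[2,6-dioxo-1-(3-methylbut-2-en-1-yl)cyclohexyl]butyl carbonate | COC(=O)OCC(=C)C(C)(C)C1(CC=C(C)C)C(=O)CCCC1=O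
A3 | alternative 2 | bis(triisopropylsilyl) ether of the 7-methylidene analogue of 27 | CC(C)=CCC/C(C)=C/C[C@]12CC(=C)C(C)(C)[C@](CC=C(C)C)(C(=O)C(C(=O)c3ccc(O[Si](C(C)C)(C(C)C)C(C)C)c(O[Si](C(C)C)(C(C)C)C(C)C)c3)=C1O)C2=O
A4 | alternative 2 | acyclic methyl ester S-ethyl thioester of the prenylmalonic acid whose quaternary carbon also carries the CMe2–C(=CH2)–CH2–CH(geranyl)–CO–CH2–CO–[3,4-bis(triisopropylsilyloxy)phenyl] chain | CC(C)=CCC/C(C)=C/CC(CC(=C)C(C)(C)[C@](CC=C(C)C)(C(=O)OC)C(=O)SCC)C(=O)CC(=O)c1ccc(O[Si](C(C)C)(C(C)C)C(C)C)c(O[Si](C(C)C)(C(C)C)C(C)C)c1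
A5 | alternative 3 | 5-geranyl-4-hydroxy-8,8-dimethyl-7-methylidene-1-prenylbicyclo[3.3.1]non-3-ene-2,9-dione | CC(C)=CCC/C(C)=C/C[C@]12CC(=C)C(C)(C)[C@](CC=C(C)C)(C(=O)C=C1O)C2=O
A6 | alternative 3 | 5-geranyl-2,2-dimethyl-3-methylidene-1-prenylbicyclo[3.1.1]heptane-6,7-dione | CC(C)=CCC/C(C)=C/CC12CC(=C)C(C)(C)C(CC=C(C)C)(C1=O)C2=O
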